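1. Target formed from one substrate and one reagent, so the gap between reagent and substrate held its charged value, 1.00 M in the alder run, where substrate was the limiting reagent. With that gap, S and R (substrate, reagent) followed from the target made, p.

| flask | substrate | reagent | free catalyst | target | time |
|---|---|---|---|---|---|
| alder | 1.00 M | 2.00 M | 0.0500 M |  |  |
| maple | 1.00 M | 2.00 M | 0.0500 M | 0.500 M |  |
| elm | 1.00 M | 1.00 M | 0.0170 M |  | 3.3 h |

| run | time / h | [target] / M |
|---|---|---|
| alder run | 0.66 | 0.235 |
| alder run | 1.3 | 0.381 |
| alder run | 2.0 | 0.476 |
| alder run | 2.6 | 0.532 |
| alder run | 3.3 | 0.575 |
| maple run | 0.66 | 0.723 |
| maple run | 1.3 | 0.817 |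
| maple run | 2.0 | 0.883 |
| maple run | 2.6 | 0.913 |
| maple run | 3.3 | 0.911 |

(readings scatter by 0.01 M)

* target in the elm run at 3.3 h, as a share of the substrate charged
* which of these the readings show (nothing beyond the main steps / the substrate kills the catalyst / a little impurity takes part of the catalyst at once / the product reacts on with the second partner / the product kills the catalyst)

2. I divided the rate of target formation by S·R and called this the activity, a. Integrated, it gave a clock θ in which time had dropped out. With S_c and R_c the charges, θ = ln(S_c·R/(R_c·S))/(R_c − S_c), and for equal charges θ = p/(S_c·S).

3. First instants. The clock at the first alder reading, divided by its time, gave the opening activity, 0.216 /M/h. By that same time the maple run, charged with 0.500 M of target, had gained 0.223 M, close to the 0.235 M of the alder run.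

4. Middle. At 2.0 h the maple run had gained 0.383 M of new target, less than the 0.476 M of the alder run. The charges of substrate, reagent and catalyst were equal in these two runs, so the added target was the one setting that differed.

5. End. Alder's activity over its last interval read 0.0952 /M/h. The last maple reading stood at 0.911 M, with 0.589 M of substrate left by the balance. I read this as target killing the catalyst.

6. Elm. Both runs had one catalyst charge, so they gave no order in catalyst. I scaled a by the charge ratio 0.340, to the first power and to the second, and ignored any loss. That gave 19.5% and 7.63%, and I committed to that range.

7. The forecast gave 19.5% (16.5% to 22.5%) and "the product kills the catalyst", holding that “Little product forms, so the decay is mild”, which is the alder run with its clock scaled as if first order in everything but substrate.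

8. The elm run gave 13.0%, and the readings showed that the product kills the catalyst. Fitted with the true steps, the root mean square residual was 0.48 in units of the scatter, against 5.2 with a catalyst that dies by itself.

    2 free catalyst ⇌ catalyst dimer, settled at all times (30.60 /M)
    catalyst dimer + substrate + reagent → target + catalyst dimer (14.90 /M²/h)
    free catalyst + target → spent catalyst + target (1.217 /M/h)

Elm's clock at 3.3 h gave a mean activity of 0.0452 /M/h, which was 0.209 of alder's opening 0.216 /M/h. Against the charge ratio, that was an apparent order in catalyst of 1.45.

Readings and results stem from a simulated flask for substances that don't exist, and the scatter is random.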